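**Retrosynthetic overview**

1. Target ⇐ C12 iodide of a trans-decalin di-tert-butyl ester; the butenolide is attached last (lactone-enolate alkylation, sulfoxide elimination, ester cleavage).
2. Ring A ⇐ six-membered lactone fused to ring B, by an ester-enolate Claisen ring contraction that forms C3–C4. Enabling feature: the carboxyl carbon C19 on quaternary C4 is 1,5 to C1 (C19–C4–C5–C10–C1), so C19 and C1 can be tied through one oxygen into a δ-lactone while C2–C3 sit on C1 as a vinyl group; HO2C(19)–C4–C3–C2=C1 of a Δ1-decalin is the γ,δ-unsaturated-acid retron.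
3. Lactone ⇐ ring-B ketone: aldol at C10 (quaternary centre), ynone reduction (sets C1, which later dictates C4), intramolecular Horner–Wadsworth–Emmons closure (C4=C5; the sp2 C5 lets the fused lactone fold into a boat and is hydrogenated to 5α-H afterwards).
4. Ring B ⇐ catalytic enantioselective Diels–Alder reaction of a 2-silyloxydiene with an acrylate (sets C9; C8 is equilibrated later).
5. Order of ring formation: ring B → temporary lactone ring → ring A (lactone ring consumed) → butenolide ring (brought in preformed, unsaturation introduced last).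

Key step: step 11

Numbering: labdane numbering throughout (ring A = C1–C5, C10; ring B = C5–C10; C17 on C8, C18/C19 on C4, C20 on C10; β = face of the C10 methyl).
Assumption: the facial senses stated for the two catalyst-controlled steps (3 and 6) follow the accepted transition-state models of these catalysts; if either proves opposite, the mirror-image catalyst is used.

**Route**

Step 1
Reactants: 1 3-(benzyloxy)propanal; 2 3-(triphenyl-λ5-phosphanylidene)butan-2-one
Product: 3 (E)-6-(benzyloxy)-3-methylhex-3-en-2-one
Conditions: toluene, 90 °C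
Reagents that add atoms: none
Why: Wittig olefination with an acyl-stabilised ylide should give the (E)-trisubstituted enone; no stereocentre is formed.

Step 2
Reactants: 3 (E)-6-(benzyloxy)-3-methylhex-3-en-2-one
Product: 4 (E)-[6-(benzyloxy)-3-methylhexa-1,3-dien-2-yl]oxy-triisopropylsilane
Conditions: LDA, THF, −78 °C; then TIPSOTf
Reagents that add atoms: triisopropylsilyl trifluoromethanesulfonate, CC(C)[Si](C(C)C)(C(C)C)OS(=O)(=O)C(F)(F)F
Why: kinetic enolisation of the methyl ketone (cross-conjugated enolate) followed by O-silylation should give the 2-silyloxydiene with the (E)-alkene untouched.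

Step 3
Reactants: 4 the silyloxydiene; 5 2,2,2-trifluoroethyl prop-2-enoate
Product: 6 2,2,2-trifluoroethyl (1S,2S)-2-[2-(benzyloxy)ethyl]-3-methyl-4-(triisopropylsilyloxy)cyclohex-3-ene-1-carboxylate (ring B; C8 ester and C9 chain cis, both β)
Conditions: (R)-3,3-diphenyl-1-(o-tolyl)tetrahydro-1H,3H-pyrrolo[1,2-c][1,3,2]oxazaborole (20 mol %), Tf2NH (18 mol %), CH2Cl2, −78 → −40 °C
Reagents that add atoms: none
Why: catalytic enantioselective Diels–Alder reaction (acrylate activated by a chiral oxazaborolidinium cation); the silyloxy group ("para") and the terminal alkyl group ("ortho") both place the ester on C8, endo approach makes C8/C9 cis, and the catalyst-shielded acrylate face fixes C8 and, through the endo mode, the retained centre C9.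

Step 4
Reactants: 6 the Diels–Alder adduct; 7 3-(trimethylsilyl)prop-2-ynal
Product: 8 2,2,2-trifluoroethyl 2-[2-(benzyloxy)ethyl]-3-[1-hydroxy-3-(trimethylsilyl)prop-2-yn-1-yl]-3-methyl-4-oxocyclohexane-1-carboxylate (C10: CH3 β, C1 α; both C1 epimers)
Conditions: TiCl4, CH2Cl2, −78 °C; aq. NaHCO3
Reagents that add atoms: none
Why: Mukaiyama aldol addition of the regiodefined tetrasubstituted enol silane; the aldehyde should add to C10 anti to the C9 chain (held pseudoaxial by A1,2 strain with the C10 methyl), which sets the quaternary centre, while C1 forms as a mixture that step 5 erases.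

Step 5
Reactants: 8 the aldol adduct
Product: 9 2,2,2-trifluoroethyl 2-[2-(benzyloxy)ethyl]-3-methyl-4-oxo-3-[3-(trimethylsilyl)prop-2-ynoyl]cyclohexane-1-carboxylate
Conditions: Dess–Martin periodinane, CH2Cl2, 0 °C → rt
Reagents that add atoms: none
Why: Dess–Martin oxidation of the secondary propargylic alcohol; the carbon between the two carbonyls is quaternary, so nothing can epimerise.

Step 6
Reactants: 9 the ynone
Product: 10 propargylic alcohol, single C1 epimer (CIP S at the carbinol carbon; spatially the arrangement that later puts the unsaturated group cis to C9 across the lactone ring)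
Conditions: Ru[(S,S)-TsNCH(Ph)CH(Ph)NH](p-cymene) (2 mol %), i-PrOH, 25 °C
Reagents that add atoms: none
Why: asymmetric transfer hydrogenation of an alkynyl ketone (outer-sphere hydride/proton transfer, base-free); alkynyl ketones are reduced fast and irreversibly while the hindered dialkyl ketone at C5 is a poor substrate, and the catalyst, not chelation, selects the carbonyl face.

Step 7
Reactants: 10 the propargylic alcohol; 11 2-(diethoxyphosphoryl)propanoic acid
Product: 12 2-(diethoxyphosphoryl)propanoate ester of 10 (mixture at the phosphorus-bearing carbon)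
Conditions: DCC, DMAP (cat.), CH2Cl2, 0 °C → rt
Reagents that add atoms: none
Why: Steglich esterification should acylate the hindered secondary alcohol without touching C1.

Step 8
Reactants: 12 the phosphonate ester
Product: 13 2,2,2-trifluoroethyl 8-[2-(benzyloxy)ethyl]-4,8a-dimethyl-3-oxo-1-[(trimethylsilyl)ethynyl]-1,5,6,7,8,8a-hexahydro-3H-isochromene-7-carboxylate (isochromene C1 = C1, C3 = C19, C4 = C4, C4a = C5, C7 = C8, C8 = C9, C8a = C10)
Conditions: NaH, THF, 0 → 65 °C
Reagents that add atoms: none
Why: intramolecular Horner–Wadsworth–Emmons olefination of the C5 ketone closes the six-membered unsaturated lactone (ring size fixes the alkene geometry); C10 is quaternary, so neither retro-aldol nor β-elimination can compete.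

Step 9
Reactants: 13 the silylethynyl lactone
Product: 14 the corresponding 1-ethynyl lactone
Conditions: TBAF, AcOH, THF, 0 °C
Reagents that add atoms: none
Why: fluoride protodesilylation of the alkynylsilane, buffered to spare the lactone and the trifluoroethyl ester.

Step 10
Reactants: 14 the ethynyl lactone
Product: 15 2,2,2-trifluoroethyl 8-[2-(benzyloxy)ethyl]-4,8a-dimethyl-3-oxo-1-vinyl-1,5,6,7,8,8a-hexahydro-3H-isochromene-7-carboxylate (vinyl cis to C9 and trans to the C10 methyl across the lactone ring)
Conditions: H2 (1 atm), Pd/CaCO3 poisoned with Pb(OAc)2 (Lindlar catalyst), quinoline, EtOAc, rt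
Reagents that add atoms: none
Why: Lindlar semihydrogenation of the terminal alkyne; the tetrasubstituted enoate alkene and the benzyl ether should be inert.

Step 11
Reactants: 15 the vinyl lactone
Product: 18 12-(benzyloxy)-13,14,15,16-tetranorlabda-1,5-diene-17,19-dioic acid 17-(2,2,2-trifluoroethyl) ester (4α-CH3 4β-CO2H 8β-ester 9α-H), via silyl dienyl ketene acetal 16 (not isolated), via silyl ester 17 (not isolated)
Conditions: TBSOTf, Et3N, toluene, 0 °C → rt, then 110 °C; then 1 M HCl, THF, rt
Reagents that add atoms: none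
Why: TBSOTf/Et3N removes a γ-hydrogen at C6 of the unsaturated lactone to give the silyl dienyl ketene acetal 16, whose C4=C19(OSi)–O–C1–C2=C3 array undergoes the [3,3] shift (C1–O breaks, C3–C4 forms) through the boat-like, bicyclo[2.2.2]-type transition state that a lactone ring imposes. The closest known reactions are the Ireland–Claisen ring contractions of 6-alkenyl δ-lactone silyl ketene acetals (lactone-to-cyclohexene and dioxanone-to-dihydropyran rearrangements) and the Ireland–Claisen rearrangements of silyl dienolates from allyl esters of α,β-unsaturated acids. Ring A closes as a six-membered carbocycle by suprafacial sigmatropic bond formation between the ketene-acetal carbon C4 and the vinyl terminus C3; the lactone carbons C4, C5, C10 and C1 are kept and the O–C19 bridge is released as the carboxyl group. The new quaternary centre C4 is controlled by C1: the vinyl group lies on the α face of the lactone ring, so C3 bonds to the α face of C4, the former lactone carbonyl becomes the β (axial) carboxyl and the methyl ends α. The step needs site-selective enolisation and a reachable boat: C10 is quaternary, so only C6 can be deprotonated and the ring oxygen cannot be eliminated, the simple C8 ester should not be enolised under soft conditions (any loss there is repaired in step 12), and the sp2 C5 removes the trans ring-fusion constraint that would stop a saturated fused lactone from folding.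

Step 12
Reactants: 18 the diene acid
Product: 20 12-(benzyloxy)-13,14,15,16-tetranorlabda-1,5-diene-17,19-dioic acid (8α-CO2H 8β-H 9α-H), via 8α methyl ester 19 (not isolated)
Conditions: NaOMe, MeOH, 60 °C; then H2O, reflux; then aq. HCl
Reagents that add atoms: water, O
Why: transesterification and base equilibration through the C8 ester enolate should place the ester equatorial (8α, trans to the C9 chain and free of the 1,3-diaxial C10 methyl), and saponification in the same flask gives the diacid; C4 has no α-hydrogen.

Step 13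
Reactants: 20 the diacid
Product: 21 di-tert-butyl 12-(benzyloxy)-13,14,15,16-tetranorlabda-1,5-diene-17,19-dioate
Conditions: Me2NCH(Ot-Bu)2, toluene, 80 °C
Reagents that add atoms: N,N-dimethylformamide di-tert-butyl acetal, CN(C)C(OC(C)(C)C)OC(C)(C)C
Why: O-alkylation of both carboxylic acids by the tert-butyl donor; bond formation is at oxygen, so the hindered tertiary C19 acid should also react.

Step 14
Reactants: 21 the diene diester
Product: 22 di-tert-butyl 12-hydroxy-13,14,15,16-tetranorlabdane-17,19-dioate (5α-H 8β-H 9α-H)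
Conditions: H2 (50 bar), 10% Pd/C, EtOAc–AcOH, 50 °C
Reagents that add atoms: none
Why: heterogeneous catalytic hydrogenation saturates C1=C2 and C5=C6 and cleaves the benzyl ether; hydrogen should add to C5=C6 from the α face, opposite the axial C10 methyl and the axial C4 ester, giving the trans-decalin.

Step 15
Reactants: 22 the hydroxy diester
Product: 23 di-tert-butyl 12-iodo-13,14,15,16-tetranorlabdane-17,19-dioate
Conditions: I2, PPh3, imidazole, CH2Cl2, 0 °C → rt
Reagents that add atoms: iodine, II
Why: Appel-type iodination of the unhindered primary alcohol.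

Step 16
Reactants: 24 3-bromodihydrofuran-2(3H)-one; 25 benzenethiol
Product: 26 3-(phenylsulfanyl)dihydrofuran-2(3H)-one (racemic)
Conditions: Et3N, CH2Cl2, 0 °C → rt
Reagents that add atoms: none
Why: SN2 displacement of the activated α-bromide by thiolate.

Step 17
Reactants: 23 the iodide; 26 3-(phenylsulfanyl)dihydrofuran-2(3H)-one
Product: 27 di-tert-butyl 13-(phenylsulfanyl)labdan-16,15-olide-17,19-dioate (both C13 epimers)
Conditions: LDA, THF, −78 °C (26); then 23, DMPU, −78 °C → rt
Reagents that add atoms: none
Why: SN2 alkylation of the sulfur-stabilised lactone enolate by the primary iodide; the tert-butyl esters are inert and the C13 mixture is erased in step 18.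

Step 18
Reactants: 27 the sulfide
Product: 29 di-tert-butyl labd-13-en-16,15-olide-17,19-dioate, via sulfoxide 28 (not isolated)
Conditions: mCPBA (1.0 equiv), CH2Cl2, −78 → 0 °C; then toluene, pyridine (cat.), 110 °C
Reagents that add atoms: none
Why: sulfide oxidation followed by thermal syn-elimination of the sulfoxide toward the ring CH2 should give the endocyclic α-alkyl butenolide, the usual outcome for α-alkyl-α-sulfinyl γ-lactones.

Step 19
Reactants: 29 the butenolide diester
Product: 30 labd-13-en-16,15-olide-17,19-dioic acid (4α-CH3, 5α-H, 8α-CO2H, 9α-H, 10β-CH3), the target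
Conditions: TFA–CH2Cl2 (1:3), rt
Reagents that add atoms: none
Why: acidolysis of both tert-butyl esters (loss of isobutene); the butenolide is stable to acid and no stereocentre is touched.

**Compound list**

1 | 3-(benzyloxy)propanal | O=CCCOCc1ccccc1 | starting material
2 | 3-(triphenyl-λ5-phosphanylidene)butan-2-one | CC(=O)C(C)=P(c1ccccc1)(c1ccccc1)c1ccccc1 | starting material
3 | (E)-6-(benzyloxy)-3-methylhex-3-en-2-one | CC(=O)/C(C)=C/CCOCc1ccccc1 | intermediate
4 | (E)-[6-(benzyloxy)-3-methylhexa-1,3-dien-2-yl]oxy-triisopropylsilane | C=C(O[Si](C(C)C)(C(C)C)C(C)C)/C(C)=C/CCOCc1ccccc1 | intermediate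
5 | 2,2,2-trifluoroethyl prop-2-enoate | C=CC(=O)OCC(F)(F)F | starting material
6 | 2,2,2-trifluoroethyl (1S,2S)-2-[2-(benzyloxy)ethyl]-3-methyl-4-(triisopropylsilyloxy)cyclohex-3-ene-1-carboxylate | CC1=C(O[Si](C(C)C)(C(C)C)C(C)C)CC[C@H](C(=O)OCC(F)(F)F)[C@@H]1CCOCc1ccccc1 | intermediate
7 | 3-(trimethylsilyl)prop-2-ynal | C[Si](C)(C)C#CC=O | starting material
8 | aldol adduct (C10 quaternary, both C1 epimers) | C[C@]1(C(O)C#C[Si](C)(C)C)C(=O)CC[C@H](C(=O)OCC(F)(F)F)[C@@H]1CCOCc1ccccc1 | intermediate
9 | ynone (C1 ketone, C5 ketone) | C[C@]1(C(=O)C#C[Si](C)(C)C)C(=O)CC[C@H](C(=O)OCC(F)(F)F)[C@@H]1CCOCc1ccccc1 | intermediate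
10 | propargylic alcohol, single C1 epimer | C[C@]1([C@H](O)C#C[Si](C)(C)C)C(=O)CC[C@H](C(=O)OCC(F)(F)F)[C@@H]1CCOCc1ccccc1 | intermediate
11 | 2-(diethoxyphosphoryl)propanoic acid | CC(C(=O)O)P(=O)(OCC)OCC | starting material
12 | 2-(diethoxyphosphoryl)propanoate of 10 | C[C@]1([C@H](OC(=O)C(C)P(=O)(OCC)OCC)C#C[Si](C)(C)C)C(=O)CC[C@H](C(=O)OCC(F)(F)F)[C@@H]1CCOCc1ccccc1 | intermediate
13 | silylethynyl unsaturated lactone | C[C@]12[C@@H](C#C[Si](C)(C)C)OC(=O)C(C)=C1CC[C@H](C(=O)OCC(F)(F)F)[C@@H]2CCOCc1ccccc1 | intermediate
14 | ethynyl unsaturated lactone | C[C@]12[C@@H](C#C)OC(=O)C(C)=C1CC[C@H](C(=O)OCC(F)(F)F)[C@@H]2CCOCc1ccccc1 | intermediate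
15 | vinyl unsaturated lactone | C[C@]12[C@@H](C=C)OC(=O)C(C)=C1CC[C@H](C(=O)OCC(F)(F)F)[C@@H]2CCOCc1ccccc1 | intermediate
16 | tert-butyldimethylsilyl dienyl ketene acetal of 15 | C[C@]12[C@@H](C=C)OC(O[Si](C)(C)C(C)(C)C)=C(C)C1=CC[C@H](C(=O)OCC(F)(F)F)[C@@H]2CCOCc1ccccc1 | intermediate
17 | tert-butyldimethylsilyl ester of 18 | C[C@]12C=CC[C@](C)(C(=O)O[Si](C)(C)C(C)(C)C)C1=CC[C@H](C(=O)OCC(F)(F)F)[C@@H]2CCOCc1ccccc1 | intermediate
18 | Δ1,Δ5-diene 19-acid, 17-trifluoroethyl ester (8β) | C[C@]12C=CC[C@](C)(C(=O)O)C1=CC[C@H](C(=O)OCC(F)(F)F)[C@@H]2CCOCc1ccccc1 | intermediate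
19 | Δ1,Δ5-diene 19-acid, 17-methyl ester (8α) | C[C@]12C=CC[C@](C)(C(=O)O)C1=CC[C@@H](C(=O)OC)[C@@H]2CCOCc1ccccc1 | intermediate
20 | Δ1,Δ5-diene 17,19-diacid (8α) | C[C@]12C=CC[C@](C)(C(=O)O)C1=CC[C@@H](C(=O)O)[C@@H]2CCOCc1ccccc1 | intermediate
21 | Δ1,Δ5-diene di-tert-butyl ester | C[C@]12C=CC[C@](C)(C(=O)OC(C)(C)C)C1=CC[C@@H](C(=O)OC(C)(C)C)[C@@H]2CCOCc1ccccc1 | intermediate
22 | saturated 12-hydroxy di-tert-butyl ester | C[C@]12CCC[C@](C)(C(=O)OC(C)(C)C)[C@@H]1CC[C@@H](C(=O)OC(C)(C)C)[C@@H]2CCO | intermediate
23 | 12-iodo di-tert-butyl ester | C[C@]12CCC[C@](C)(C(=O)OC(C)(C)C)[C@@H]1CC[C@@H](C(=O)OC(C)(C)C)[C@@H]2CCI | intermediate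
24 | 3-bromodihydrofuran-2(3H)-one | O=C1OCCC1Br | starting material
25 | benzenethiol | Sc1ccccc1 | starting material
26 | 3-(phenylsulfanyl)dihydrofuran-2(3H)-one | O=C1OCCC1Sc1ccccc1 | intermediate
27 | 13-(phenylsulfanyl) lactone di-tert-butyl ester (C13 epimers) | C[C@]12CCC[C@](C)(C(=O)OC(C)(C)C)[C@@H]1CC[C@@H](C(=O)OC(C)(C)C)[C@@H]2CCC1(Sc2ccccc2)CCOC1=O | intermediate
28 | 13-(phenylsulfinyl) lactone di-tert-butyl ester | C[C@]12CCC[C@](C)(C(=O)OC(C)(C)C)[C@@H]1CC[C@@H](C(=O)OC(C)(C)C)[C@@H]2CCC1(S(=O)c2ccccc2)CCOC1=O | intermediate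
29 | di-tert-butyl labd-13-en-16,15-olide-17,19-dioate | C[C@]12CCC[C@](C)(C(=O)OC(C)(C)C)[C@@H]1CC[C@@H](C(=O)OC(C)(C)C)[C@@H]2CCC1=CCOC1=O | intermediate
30 | labd-13-en-16,15-olide-17,19-dioic acid (CNP0478950.1) | C[C@]12CCC[C@](C)(C(=O)O)[C@@H]1CC[C@@H](C(=O)O)[C@@H]2CCC1=CCOC1=O | target

**Step count and weak points**

Total step count: 19. Longest linear sequence: 18 steps (steps 1–15 and 17–19; step 16 is a one-step side branch).

Steps most likely to fail:

Step 11 (key step). What may go wrong: the fused lactone may not fold into the boat needed for the sigmatropic shift, or ionisation of the allylic C1–O bond by the silyl triflate may outrun it, both made worse by crowding at the forming quaternary carbon. The fallback sets out from 10 and comes back at 21; it keeps the ring contraction but makes the quaternary centre afterwards by alkylation. Compound 10 would be esterified with 2-(diethoxyphosphoryl)acetic acid (DCC, DMAP) to the phosphonoacetate F1, cyclised (NaH, THF) to the 4-desmethyl silylethynyl lactone F2, desilylated (TBAF, AcOH) to the ethynyl lactone F3 and semihydrogenated to the vinyl lactone F4. The same silyl ketene acetal rearrangement, now forming a tertiary instead of a quaternary carbon, would give the 4-desmethyl diene acid F5. This would be equilibrated and saponified (NaOMe, MeOH; H2O) to the diacid F6 and converted with Me2NCH(Ot-Bu)2 into the di-tert-butyl ester F7. Deprotonation of F7 at C4 (LDA, THF–DMPU, −78 °C) and methylation with MeI from the α face, away from the C10 methyl (the classical C4 alkylation of resin-acid esters), would give 21.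

Step 8. What may go wrong: slow attack of the phosphonate carbanion on the neopentyl-type C5 ketone, with ester cleavage or epimerisation at C8 taking over. The fallback sets out from 10 and comes back at 13. Acylation of 10 with 2-bromopropanoyl bromide and pyridine would give the bromo ester F8. An intramolecular Reformatsky addition with SmI2 (THF, −78 °C) onto the C5 ketone would give the β-hydroxy lactone F9. Dehydration (SOCl2, pyridine, or Burgess reagent) would give 13; a Δ5 isomer, if formed, leads to the same ketene acetal in step 11.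

Step 14. What may go wrong: poor facial selectivity, or stalled reduction, at the hindered trisubstituted C5=C6 alkene on the metal surface. The fallback sets out from 21 and comes back at 22. Hydrogen-atom-transfer reduction (Mn(dpm)3, PhSiH3, t-BuOOH, i-PrOH, rt) makes the tertiary C5 radical, which is quenched from the axial α side under thermodynamic control to give the trans-fused 5α-H benzyl ether F10, with C1=C2 still present. Mild hydrogenation (H2 1 atm, Pd/C, EtOAc) would then saturate C1=C2 and cleave the benzyl ether to give 22.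

**Further compounds**

F1 | step 11 | 2-(diethoxyphosphoryl)acetate of 10 | C[C@]1([C@H](OC(=O)CP(=O)(OCC)OCC)C#C[Si](C)(C)C)C(=O)CC[C@H](C(=O)OCC(F)(F)F)[C@@H]1CCOCc1ccccc1
F2 | step 11 | 4-desmethyl silylethynyl unsaturated lactone | C[C@]12[C@@H](C#C[Si](C)(C)C)OC(=O)C=C1CC[C@H](C(=O)OCC(F)(F)F)[C@@H]2CCOCc1ccccc1
F3 | step 11 | 4-desmethyl ethynyl unsaturated lactone | C[C@]12[C@@H](C#C)OC(=O)C=C1CC[C@H](C(=O)OCC(F)(F)F)[C@@H]2CCOCc1ccccc1
F4 | step 11 | 4-desmethyl vinyl unsaturated lactone | C[C@]12[C@@H](C=C)OC(=O)C=C1CC[C@H](C(=O)OCC(F)(F)F)[C@@H]2CCOCc1ccccc1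
F5 | step 11 | 4-desmethyl Δ1,Δ5-diene 19-acid, 17-trifluoroethyl ester | C[C@]12C=CC[C@H](C(=O)O)C1=CC[C@H](C(=O)OCC(F)(F)F)[C@@H]2CCOCc1ccccc1
F6 | step 11 | 4-desmethyl Δ1,Δ5-diene 17,19-diacid (8α) | C[C@]12C=CC[C@H](C(=O)O)C1=CC[C@@H](C(=O)O)[C@@H]2CCOCc1ccccc1
F7 | step 11 | 4-desmethyl Δ1,Δ5-diene di-tert-butyl ester | C[C@]12C=CC[C@H](C(=O)OC(C)(C)C)C1=CC[C@@H](C(=O)OC(C)(C)C)[C@@H]2CCOCc1ccccc1
F8 | step 8 | 2-bromopropanoate of 10 (mixture at the bromine-bearing carbon) | C[C@]1([C@H](OC(=O)C(C)Br)C#C[Si](C)(C)C)C(=O)CC[C@H](C(=O)OCC(F)(F)F)[C@@H]1CCOCc1ccccc1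
F9 | step 8 | 5-hydroxy saturated lactone (C4 and C5 epimers) | C[C@]12[C@@H](C#C[Si](C)(C)C)OC(=O)C(C)C1(O)CC[C@H](C(=O)OCC(F)(F)F)[C@@H]2CCOCc1ccccc1
F10 | step 14 | 5α-H Δ1-ene 12-benzyl ether di-tert-butyl ester | C[C@]12C=CC[C@](C)(C(=O)OC(C)(C)C)[C@@H]1CC[C@@H](C(=O)OC(C)(C)C)[C@@H]2CCOCc1ccccc1
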